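**Strategy.** The route rests on cutting the two ring alkenes, C3=C4 of the 2H-pyran ring (O1–C2–C3–C4–C4a–C8a) and C7'=C8' of the butenolide ring, back to four terminal alkenes; each is a cis alkene held in an oxygen heterocycle. One treatment with the second-generation Grubbs catalyst (H2IMes)(PCy3)Cl2Ru=CHPh then closes both rings with loss of two ethylenes. The precursor is an acyclic tetraene: an (R)-aryl tertiary allyl ether at C2 with an ortho vinyl group on the arene, and an (R)-secondary 2-methylidene ester at C6' that carries a vinyl group. C2 is set by palladium-catalysed asymmetric O-allylation, C6' by an oxazolidinone glycolate alkylation.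

Key step: step 20

Locants: chromene O1, C2, C3, C4, C4a, C5–C8, C8a; side chain C1'–C5' from C2; lactone carbinol C6'; lactone alkene C7'=C8'.

Assumption: in step 4 the (R,R)-ligand with the (E)-carbonate is taken to give the (R)-ether; should the facial sense prove the reverse, the (S,S)-ligand is used and nothing else changes.

**Arene and side chain**

Step 1
Reactants: 1 2-methylhydroquinone
Product: 2 4-(tert-butyldimethylsilyloxy)-2-methylphenol
Conditions: TBSCl (1.0 equiv), imidazole, DMF, 0 °C
Reagents that add atoms: tert-butyldimethylsilyl chloride, CC(C)(C)[Si](C)(C)Cl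
Why: Silyl ether formation should favour the C4 hydroxyl, which lacks the ortho methyl group that shields the other hydroxyl, and one equivalent of silyl chloride at 0 °C limits bis-silylation, the minor regioisomer and the bis-ether being removed by chromatography.

Step 2
Reactants: 2 4-(tert-butyldimethylsilyloxy)-2-methylphenol
Product: 3 2-bromo-4-(tert-butyldimethylsilyloxy)-6-methylphenol
Conditions: NBS (1.0 equiv), i-Pr2NH (0.1 equiv), CH2Cl2, 0 °C
Reagents that add atoms: N-bromosuccinimide, O=C1CCC(=O)N1Br
Why: Electrophilic aromatic bromination of a para-blocked phenol goes to the one free position ortho to the hydroxyl group, because the free phenol is a much stronger activator than the silyl ether and directs the amine-activated bromine donor through hydrogen bonding.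

Step 3
Reactants: 4 geraniol
Product: 5 geranyl methyl carbonate
Conditions: ClCO2Me, pyridine, CH2Cl2, 0 °C
Reagents that add atoms: methyl chloroformate, COC(=O)Cl
Why: Acylation of the primary allylic alcohol with a chloroformate gives the allylic carbonate, a leaving group that zerovalent palladium ionises readily and that releases its own base.

Step 4
Reactants: 3 2-bromo-4-(tert-butyldimethylsilyloxy)-6-methylphenol, 5 geranyl methyl carbonate
Product: 6 (R)-2-bromo-4-(tert-butyldimethylsilyloxy)-6-methylphenyl 3,7-dimethylocta-1,6-dien-3-yl ether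
Conditions: Pd2(dba)3·CHCl3 (2 mol %), (1R,2R)-N,N'-bis[2-(diphenylphosphino)benzoyl]cyclohexane-1,2-diamine (6 mol %), CH2Cl2, rt
Reagents that add atoms: none
Why: Tsuji–Trost-type asymmetric allylic etherification, in which zerovalent palladium ionises the carbonate to a 1,1-disubstituted π-allyl complex, the methoxide set free deprotonates the phenol, and the phenoxide (ortho and para positions blocked, so only O-attack is possible) adds to the more substituted allyl terminus on the face left open by the chiral diamide bisphosphine ligand, which sets C2 as (R).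

Step 5
Reactants: 6 (R)-2-bromo-4-(tert-butyldimethylsilyloxy)-6-methylphenyl 3,7-dimethylocta-1,6-dien-3-yl ether
Product: 7 (R)-4-(tert-butyldimethylsilyloxy)-2-methyl-6-vinylphenyl 3,7-dimethylocta-1,6-dien-3-yl ether
Conditions: Bu3SnCH=CH2 (1.5 equiv), Pd(PPh3)4 (5 mol %), BHT (cat.), toluene, 90 °C
Reagents that add atoms: tributyl(vinyl)stannane, C=C[Sn](CCCC)(CCCC)CCCC
Why: Stille coupling of the aryl bromide with a vinylstannane needs neither base nor fluoride, so the aryl silyl ether survives, and a moderate temperature with Pd(PPh3)4 is chosen to keep ionisation of the tertiary allyl aryl ether by zerovalent palladium slow.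

Step 6
Reactants: 7 (R)-4-(tert-butyldimethylsilyloxy)-2-methyl-6-vinylphenyl 3,7-dimethylocta-1,6-dien-3-yl ether
Product: 8 (2E,6R)-6-[4-(tert-butyldimethylsilyloxy)-2-methyl-6-vinylphenoxy]-2,6-dimethylocta-2,7-dien-1-ol
Conditions: SeO2 (0.3 equiv), t-BuOOH (3 equiv), CH2Cl2, rt, stopped before full conversion
Reagents that add atoms: tert-butyl hydroperoxide, CC(C)(C)OO (its oxygen is passed on through selenium dioxide, O=[Se]=O)
Why: Selenium dioxide allylic oxidation (ene reaction followed by a [2,3]-sigmatropic shift) attacks the (E)-methyl group at the more substituted end of the trisubstituted alkene and gives the (E)-allylic alcohol, while the two vinyl groups carry no allylic hydrogen.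

Step 7
Reactants: 8 (2E,6R)-6-[4-(tert-butyldimethylsilyloxy)-2-methyl-6-vinylphenoxy]-2,6-dimethylocta-2,7-dien-1-ol
Product: 9 (3R,6E)-8-bromo-3-[4-(tert-butyldimethylsilyloxy)-2-methyl-6-vinylphenoxy]-3,7-dimethylocta-1,6-diene
Conditions: CBr4, PPh3, CH2Cl2, 0 °C
Reagents that add atoms: carbon tetrabromide, BrC(Br)(Br)Br
Why: The Appel reaction turns the primary allylic alcohol into the bromide under neutral conditions at low temperature, without allylic transposition and without acid that could harm the tertiary aryl ether.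

**Glycolate auxiliary**

Step 8
Reactants: 10 (S)-4-benzyl-2-oxazolidinone, 11 (benzyloxy)acetyl chloride
Product: 13 (S)-4-benzyl-3-(benzyloxyacetyl)oxazolidin-2-one, via lithium oxazolidinide 12 (not isolated)
Conditions: n-BuLi, THF, −78 °C; then 11, −78 → 0 °C
Reagents that add atoms: none
Why: N-Acylation of the lithiated oxazolidinone with an acid chloride is the standard entry to an Evans imide.

Step 9
Reactants: 13 (S)-4-benzyl-3-(benzyloxyacetyl)oxazolidin-2-one
Product: 14 (S)-4-benzyl-3-(hydroxyacetyl)oxazolidin-2-one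
Conditions: H2 (1 atm), 10% Pd/C, EtOAc, rt
Reagents that add atoms: none
Why: Hydrogenolysis of the O-benzyl ether frees the hydroxyl group and leaves the imide and the C-benzyl group untouched.

Step 10
Reactants: 14 (S)-4-benzyl-3-(hydroxyacetyl)oxazolidin-2-one
Product: 15 (S)-4-benzyl-3-[(triethylsilyloxy)acetyl]oxazolidin-2-one
Conditions: Et3SiCl, imidazole, CH2Cl2, 0 °C
Reagents that add atoms: chlorotriethylsilane, CC[Si](CC)(CC)Cl
Why: Silylation of the primary alcohol installs a triethylsilyl ether that should survive enolate, hydride, periodinane and ylide chemistry and can later be removed by weak acid without loss of the aryl tert-butyldimethylsilyl ether.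

**Joining the fragments and building the C6' vinyl carbinol**

Step 11
Reactants: 15 (S)-4-benzyl-3-[(triethylsilyloxy)acetyl]oxazolidin-2-one, 9 (3R,6E)-8-bromo-3-[4-(tert-butyldimethylsilyloxy)-2-methyl-6-vinylphenoxy]-3,7-dimethylocta-1,6-diene
Product: 17 (S)-4-benzyl-3-{(2R,4E,8R)-8-[4-(tert-butyldimethylsilyloxy)-2-methyl-6-vinylphenoxy]-4,8-dimethyl-2-(triethylsilyloxy)deca-4,9-dienoyl}oxazolidin-2-one, via sodium glycolate enolate 16 (not isolated)
Conditions: 15 (2 equiv), NaN(SiMe3)2 (2 equiv), THF, −78 °C; then 9 (1 equiv), Bu4NI (cat.), −78 → −45 °C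
Reagents that add atoms: none
Why: Evans-type glycolate alkylation, in which the chelated sodium (Z)-enolate is shielded on one face by the benzyl group of the (S)-oxazolidinone, so the allylic bromide adds to the opposite face and sets C6' as (R).

Step 12
Reactants: 17 (S)-4-benzyl-3-{(2R,4E,8R)-8-[4-(tert-butyldimethylsilyloxy)-2-methyl-6-vinylphenoxy]-4,8-dimethyl-2-(triethylsilyloxy)deca-4,9-dienoyl}oxazolidin-2-one
Product: 18 (2R,4E,8R)-8-[4-(tert-butyldimethylsilyloxy)-2-methyl-6-vinylphenoxy]-4,8-dimethyl-2-(triethylsilyloxy)deca-4,9-dien-1-ol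
Conditions: LiBH4, MeOH (1 equiv), Et2O, 0 °C
Reagents that add atoms: none
Why: Hydride cleavage of the exocyclic imide carbonyl (reductive removal of the Evans auxiliary) gives the primary alcohol and the recoverable oxazolidinone, and the weakly basic borate medium at 0 °C should neither epimerise C6' nor move the triethylsilyl group.

Step 13
Reactants: 18 (2R,4E,8R)-8-[4-(tert-butyldimethylsilyloxy)-2-methyl-6-vinylphenoxy]-4,8-dimethyl-2-(triethylsilyloxy)deca-4,9-dien-1-ol
Product: 19 (2R,4E,8R)-8-[4-(tert-butyldimethylsilyloxy)-2-methyl-6-vinylphenoxy]-4,8-dimethyl-2-(triethylsilyloxy)deca-4,9-dienal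
Conditions: Dess–Martin periodinane, pyridine, CH2Cl2, 0 °C → rt
Reagents that add atoms: none
Why: Dess–Martin oxidation buffered with pyridine gives the α-silyloxy aldehyde without epimerisation and without touching the alkenes or the electron-rich arene.

Step 14
Reactants: 19 (2R,4E,8R)-8-[4-(tert-butyldimethylsilyloxy)-2-methyl-6-vinylphenoxy]-4,8-dimethyl-2-(triethylsilyloxy)deca-4,9-dienal
Product: 20 (3R,6E,9R)-3-[4-(tert-butyldimethylsilyloxy)-2-methyl-6-vinylphenoxy]-3,7-dimethyl-9-(triethylsilyloxy)undeca-1,6,10-triene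
Conditions: Ph3PCH3Br, KN(SiMe3)2, THF, 0 °C; then 19, −78 → 0 °C
Reagents that add atoms: methyltriphenylphosphonium bromide, C[P+](c1ccccc1)(c1ccccc1)c1ccccc1.[Br-]
Why: Wittig methylenation with the unstabilised ylide at low temperature turns the crude aldehyde into the C6' vinyl group faster than the α-stereocentre can epimerise.

Step 15
Reactants: 20 (3R,6E,9R)-3-[4-(tert-butyldimethylsilyloxy)-2-methyl-6-vinylphenoxy]-3,7-dimethyl-9-(triethylsilyloxy)undeca-1,6,10-triene
Product: 21 (3R,5E,9R)-9-[4-(tert-butyldimethylsilyloxy)-2-methyl-6-vinylphenoxy]-5,9-dimethylundeca-1,5,10-trien-3-ol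
Conditions: PPTS (0.2 equiv), MeOH, rt
Reagents that add atoms: none
Why: Acid-catalysed methanolysis removes the secondary alkyl triethylsilyl ether, while the aryl tert-butyldimethylsilyl ether and the tertiary allyl aryl ether are stable to this weak acid.

**Acid fragment**

Step 16
Reactants: 22 triethyl phosphonoacetate, 23 5-bromo-2-methylpent-2-ene
Product: 25 ethyl 2-(diethoxyphosphoryl)-6-methylhept-5-enoate, via sodium phosphonoacetate carbanion 24 (not isolated)
Conditions: NaH, DMF, 0 °C → rt; then 23, NaI (cat.), 60 °C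
Reagents that add atoms: none
Why: SN2 C-alkylation of the sodium salt of the phosphonoacetate with a primary alkyl bromide installs the 4-methylpent-3-enyl chain.

Step 17
Reactants: 25 ethyl 2-(diethoxyphosphoryl)-6-methylhept-5-enoate
Product: 26 ethyl 6-methyl-2-methylidenehept-5-enoate
Conditions: aq. HCHO (37%), K2CO3, H2O/THF, rt
Reagents that add atoms: formaldehyde, C=O
Why: Horner–Wadsworth–Emmons olefination with formaldehyde turns the α-substituted phosphonoacetate into the α-methylene ester.

Step 18
Reactants: 26 ethyl 6-methyl-2-methylidenehept-5-enoate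
Product: 28 6-methyl-2-methylidenehept-5-enoic acid, via lithium carboxylate 27 (not isolated)
Conditions: LiOH, THF/H2O, rt; then 1 M HCl
Reagents that add atoms: lithium hydroxide, [Li+].[OH-]
Why: Saponification of the ethyl ester followed by acidification gives the acid, and conjugate addition of hydroxide to the α-substituted acrylate is slow at room temperature.

**Precursor, key step and release of the target**

Step 19
Reactants: 21 (3R,5E,9R)-9-[4-(tert-butyldimethylsilyloxy)-2-methyl-6-vinylphenoxy]-5,9-dimethylundeca-1,5,10-trien-3-ol, 28 6-methyl-2-methylidenehept-5-enoic acid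
Product: 29 (3R,5E,9R)-9-[4-(tert-butyldimethylsilyloxy)-2-methyl-6-vinylphenoxy]-5,9-dimethylundeca-1,5,10-trien-3-yl 6-methyl-2-methylidenehept-5-enoate (open-chain tetraene)
Conditions: 28 (1.5 equiv), DCC, DMAP (0.2 equiv), CH2Cl2, 0 °C → rt
Reagents that add atoms: none
Why: Steglich esterification acylates the secondary allylic alcohol on oxygen, so the C6' configuration is retained.

Step 20
Reactants: 29 open-chain tetraene
Product: 31 6-O-tert-butyldimethylsilyl ether of 2'-epi-tuberatolide B, via chromene acrylate ester 30 (not isolated)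
Conditions: second-generation Grubbs catalyst (H2IMes)(PCy3)Cl2Ru=CHPh (10 mol %, two portions), CH2Cl2 (0.002 M), 40 °C
Reagents that add atoms: none
Why: The benzylidene complex (H2IMes)(PCy3)Cl2Ru=CHPh exchanges first with the two unhindered monosubstituted alkenes (the styrene and the C6' vinyl group), and each new ruthenium carbene adds to its tethered partner through a ruthenacyclobutane that collapses with loss of ethylene, which is ordinary ring-closing metathesis of oxygen-tethered dienes as known separately for 2-vinylaryl tertiary allyl ethers (giving 2H-chromenes) and for allyl α-substituted acrylates (giving butenolides). The pyran ring closes in a six-membered mode, the styrenyl carbene at C4 engaging the hindered C2 vinyl group to form C3=C4, and the butenolide closes in a five-membered mode, the C6' alkylidene engaging the 1,1-disubstituted acrylate to form C7'=C8'; both ring sizes allow only the cis alkene. No stereocentre is created, and C2 and C6' sit on a tertiary ether carbon and a secondary ester carbon that the catalyst does not touch, so both configurations pass through unchanged. The selectivity needed is chemoselectivity among six alkenes: the C2 vinyl group must meet the styrene and not C3'=C4' (a cyclopentene closure that would cut the chain), and this is secured because initiation at a vinyl group on a quaternary carbon is slow, whereas the styrenyl carbene has only the six-ring closure open to it. The two trisubstituted chain alkenes react far more slowly and could only close four-membered or eight-membered rings, high dilution suppresses cross metathesis, and gentle heating drives the slower acrylate closure to completion.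

Step 21
Reactants: 31 6-O-tert-butyldimethylsilyl ether of 2'-epi-tuberatolide B
Product: 32 2'-epi-tuberatolide B
Conditions: Bu4NF (1.1 equiv), AcOH (1.1 equiv), THF, 0 °C
Reagents that add atoms: none
Why: Fluoride cleavage of the aryl silyl ether, buffered with acetic acid so that the γ-hydrogen of the butenolide at C6' is not removed, frees the phenol and should leave both stereocentres and the chromene intact.

**Compound list**

1 | 2-methylhydroquinone | Cc1cc(O)ccc1O | starting material
2 | 4-(tert-butyldimethylsilyloxy)-2-methylphenol | Cc1cc(O[Si](C)(C)C(C)(C)C)ccc1O | intermediate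
3 | 2-bromo-4-(tert-butyldimethylsilyloxy)-6-methylphenol | Cc1cc(O[Si](C)(C)C(C)(C)C)cc(Br)c1O | intermediate
4 | geraniol | CC(C)=CCC/C(C)=C/CO | starting material
5 | geranyl methyl carbonate | CC(C)=CCC/C(C)=C/COC(=O)OC | intermediate
6 | (R)-2-bromo-4-(tert-butyldimethylsilyloxy)-6-methylphenyl 3,7-dimethylocta-1,6-dien-3-yl ether | Cc1cc(O[Si](C)(C)C(C)(C)C)cc(Br)c1O[C@@](C)(C=C)CCC=C(C)C | intermediate
7 | (R)-4-(tert-butyldimethylsilyloxy)-2-methyl-6-vinylphenyl 3,7-dimethylocta-1,6-dien-3-yl ether | C=Cc1cc(O[Si](C)(C)C(C)(C)C)cc(C)c1O[C@@](C)(C=C)CCC=C(C)C | intermediate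
8 | (2E,6R)-6-[4-(tert-butyldimethylsilyloxy)-2-methyl-6-vinylphenoxy]-2,6-dimethylocta-2,7-dien-1-ol | C=Cc1cc(O[Si](C)(C)C(C)(C)C)cc(C)c1O[C@@](C)(C=C)CC/C=C(C)/CO | intermediate
9 | (3R,6E)-8-bromo-3-[4-(tert-butyldimethylsilyloxy)-2-methyl-6-vinylphenoxy]-3,7-dimethylocta-1,6-diene | C=Cc1cc(O[Si](C)(C)C(C)(C)C)cc(C)c1O[C@@](C)(C=C)CC/C=C(C)/CBr | intermediate
10 | (S)-4-benzyl-2-oxazolidinone | O=C1N[C@@H](Cc2ccccc2)CO1 | starting material
11 | (benzyloxy)acetyl chloride | O=C(Cl)COCc1ccccc1 | starting material
12 | lithium (S)-4-benzyl-2-oxooxazolidin-3-ide | [Li+].O=C1[N-][C@@H](Cc2ccccc2)CO1 | intermediate (not isolated)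
13 | (S)-4-benzyl-3-(benzyloxyacetyl)oxazolidin-2-one | O=C(COCc1ccccc1)N1[C@@H](Cc2ccccc2)COC1=O | intermediate
14 | (S)-4-benzyl-3-(hydroxyacetyl)oxazolidin-2-one | O=C(CO)N1[C@@H](Cc2ccccc2)COC1=O | intermediate
15 | (S)-4-benzyl-3-[(triethylsilyloxy)acetyl]oxazolidin-2-one | CC[Si](CC)(CC)OCC(=O)N1[C@@H](Cc2ccccc2)COC1=O | intermediate
16 | sodium (Z)-enolate of 15 | [Na+].CC[Si](CC)(CC)O/C=C(\[O-])N1[C@@H](Cc2ccccc2)COC1=O | intermediate (not isolated)
17 | (S)-4-benzyl-3-{(2R,4E,8R)-8-[4-(tert-butyldimethylsilyloxy)-2-methyl-6-vinylphenoxy]-4,8-dimethyl-2-(triethylsilyloxy)deca-4,9-dienoyl}oxazolidin-2-one | C=Cc1cc(O[Si](C)(C)C(C)(C)C)cc(C)c1O[C@@](C)(C=C)CC/C=C(C)/C[C@@H](O[Si](CC)(CC)CC)C(=O)N1[C@@H](Cc2ccccc2)COC1=O | intermediate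
18 | (2R,4E,8R)-8-[4-(tert-butyldimethylsilyloxy)-2-methyl-6-vinylphenoxy]-4,8-dimethyl-2-(triethylsilyloxy)deca-4,9-dien-1-ol | C=Cc1cc(O[Si](C)(C)C(C)(C)C)cc(C)c1O[C@@](C)(C=C)CC/C=C(C)/C[C@@H](O[Si](CC)(CC)CC)CO | intermediate
19 | (2R,4E,8R)-8-[4-(tert-butyldimethylsilyloxy)-2-methyl-6-vinylphenoxy]-4,8-dimethyl-2-(triethylsilyloxy)deca-4,9-dienal | C=Cc1cc(O[Si](C)(C)C(C)(C)C)cc(C)c1O[C@@](C)(C=C)CC/C=C(C)/C[C@@H](O[Si](CC)(CC)CC)C=O | intermediate
20 | (3R,6E,9R)-3-[4-(tert-butyldimethylsilyloxy)-2-methyl-6-vinylphenoxy]-3,7-dimethyl-9-(triethylsilyloxy)undeca-1,6,10-triene | C=Cc1cc(O[Si](C)(C)C(C)(C)C)cc(C)c1O[C@@](C)(C=C)CC/C=C(C)/C[C@@H](O[Si](CC)(CC)CC)C=C | intermediate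
21 | (3R,5E,9R)-9-[4-(tert-butyldimethylsilyloxy)-2-methyl-6-vinylphenoxy]-5,9-dimethylundeca-1,5,10-trien-3-ol | C=Cc1cc(O[Si](C)(C)C(C)(C)C)cc(C)c1O[C@@](C)(C=C)CC/C=C(C)/C[C@@H](O)C=C | intermediate
22 | triethyl phosphonoacetate | CCOC(=O)CP(=O)(OCC)OCC | starting material
23 | 5-bromo-2-methylpent-2-ene | CC(C)=CCCBr | starting material
24 | sodium salt of triethyl phosphonoacetate | [Na+].CCOC(=O)[CH-]P(=O)(OCC)OCC | intermediate (not isolated)
25 | ethyl 2-(diethoxyphosphoryl)-6-methylhept-5-enoate (racemic) | CCOC(=O)C(CCC=C(C)C)P(=O)(OCC)OCC | intermediate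
26 | ethyl 6-methyl-2-methylidenehept-5-enoate | CCOC(=O)C(=C)CCC=C(C)C | intermediate
27 | lithium 6-methyl-2-methylidenehept-5-enoate | [Li+].[O-]C(=O)C(=C)CCC=C(C)C | intermediate (not isolated)
28 | 6-methyl-2-methylidenehept-5-enoic acid | OC(=O)C(=C)CCC=C(C)C | intermediate
29 | (3R,5E,9R)-9-[4-(tert-butyldimethylsilyloxy)-2-methyl-6-vinylphenoxy]-5,9-dimethylundeca-1,5,10-trien-3-yl 6-methyl-2-methylidenehept-5-enoate (open-chain tetraene, key-step precursor) | C=Cc1cc(O[Si](C)(C)C(C)(C)C)cc(C)c1O[C@@](C)(C=C)CC/C=C(C)/C[C@H](C=C)OC(=O)C(=C)CCC=C(C)C | intermediate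
30 | (3R,5E)-8-[(2R)-6-(tert-butyldimethylsilyloxy)-2,8-dimethyl-2H-chromen-2-yl]-5-methylocta-1,5-dien-3-yl 6-methyl-2-methylidenehept-5-enoate | C=C[C@@H](C/C(C)=C/CC[C@]1(C)C=Cc2cc(O[Si](C)(C)C(C)(C)C)cc(C)c2O1)OC(=O)C(=C)CCC=C(C)C | intermediate (not isolated)
31 | (5R)-5-{(2E)-5-[(2R)-6-(tert-butyldimethylsilyloxy)-2,8-dimethyl-2H-chromen-2-yl]-2-methylpent-2-en-1-yl}-3-(4-methylpent-3-en-1-yl)furan-2(5H)-one (6-O-TBS ether of the target) | CC(C)=CCCC1=C[C@@H](C/C(C)=C/CC[C@]2(C)C=Cc3cc(O[Si](C)(C)C(C)(C)C)cc(C)c3O2)OC1=O | intermediate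
32 | 2'-epi-tuberatolide B, (5R)-5-{(2E)-5-[(2R)-6-hydroxy-2,8-dimethyl-2H-chromen-2-yl]-2-methylpent-2-en-1-yl}-3-(4-methylpent-3-en-1-yl)furan-2(5H)-one | CC(C)=CCCC1=C[C@@H](C/C(C)=C/CC[C@]2(C)C=Cc3cc(O)cc(C)c3O2)OC1=O | target

**Step count**

Total: 21 steps. Longest linear sequence: 14 steps (1, 2, 4–7, 11–15, 19–21) from 2-methylhydroquinone.

**Steps most likely to fail**

Step 4 (asymmetric O-allylation). The phenoxide has substituents at both ortho positions and may attack the unsubstituted allyl terminus, giving the linear geranyl ether, or add with poor facial selectivity. The fallback sets out from bromophenol 3 and replaces catalytic asymmetric induction by a racemic C–O bond formation followed by resolution. Racemic 3,7-dimethyloct-6-en-1-yn-3-ol (CC(C)=CCCC(C)(O)C#C) is converted in the flask with trifluoroacetic anhydride and DBU in MeCN at −5 °C into 3,7-dimethyloct-6-en-1-yn-3-yl trifluoroacetate F1. With 3 and CuCl2 (cat.), F1 should give the racemic aryl propargyl ether F2 by copper-catalysed propargylic etherification, which tolerates hindered phenols. Semi-hydrogenation (H2, Pd/CaCO3 poisoned with Pb(OAc)2, quinoline) leads to the racemic vinyl ether F3. Preparative chiral-phase HPLC then delivers the (R)-enantiomer, identified against the enriched sample from step 4, which is compound 6.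

Step 5 (vinylation). Zerovalent palladium may ionise the tertiary allyl aryl ether, with loss of the C2 configuration or of the whole side chain, or the arylpalladium intermediate may insert into the neighbouring C2 vinyl group in a 5-exo Heck cyclisation before transmetalation. The fallback sets out from bromide 6 and uses no palladium. Bromine–lithium exchange (t-BuLi, 2 equiv, Et2O, −78 °C) gives the aryllithium F4. A DMF quench gives 5-(tert-butyldimethylsilyloxy)-2-{[(3R)-3,7-dimethylocta-1,6-dien-3-yl]oxy}-3-methylbenzaldehyde F5. Wittig methylenation (Ph3PCH3Br, KN(SiMe3)2, THF) returns to styrene 7.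

Step 20 (double ring closure). Closure of the trisubstituted butenolide from the 1,1-disubstituted acrylate may stall after the chromene has formed, or the catalyst may be consumed by cross metathesis of the acrylate. The fallback sets out from aldehyde 19, builds the butenolide without metathesis and leaves only the easier chromene closure. Bromide 23 alkylates methyl bis(2,2,2-trifluoroethyl)phosphonoacetate (NaH, NaI, DMSO) to give methyl 2-[bis(2,2,2-trifluoroethoxy)phosphoryl]-6-methylhept-5-enoate F6. Still–Gennari olefination of 19 with F6 (KN(SiMe3)2, 18-crown-6, THF, −78 °C) should give the (Z)-enoate F7. PPTS in methanol removes the triethylsilyl group, and the γ-hydroxy (Z)-ester lactonises to the butenolide triene F8. A single ring-closing metathesis of the styrene and C2 vinyl groups of F8 with (H2IMes)(PCy3)Cl2Ru=CHPh in dilute CH2Cl2 then gives compound 31.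

**Further compounds**

F1 | step 4 | 3,7-dimethyloct-6-en-1-yn-3-yl trifluoroacetate (racemic, made in the flask) | CC(C)=CCCC(C)(C#C)OC(=O)C(F)(F)F
F2 | step 4 | racemic 2-bromo-4-(tert-butyldimethylsilyloxy)-6-methylphenyl 3,7-dimethyloct-6-en-1-yn-3-yl ether | Cc1cc(O[Si](C)(C)C(C)(C)C)cc(Br)c1OC(C)(C#C)CCC=C(C)C
F3 | step 4 | racemic 2-bromo-4-(tert-butyldimethylsilyloxy)-6-methylphenyl 3,7-dimethylocta-1,6-dien-3-yl ether | Cc1cc(O[Si](C)(C)C(C)(C)C)cc(Br)c1OC(C)(C=C)CCC=C(C)C
F4 | step 5 | (R)-{5-(tert-butyldimethylsilyloxy)-2-[(3,7-dimethylocta-1,6-dien-3-yl)oxy]-3-methylphenyl}lithium | [Li]c1cc(O[Si](C)(C)C(C)(C)C)cc(C)c1O[C@@](C)(C=C)CCC=C(C)C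
F5 | step 5 | 5-(tert-butyldimethylsilyloxy)-2-{[(3R)-3,7-dimethylocta-1,6-dien-3-yl]oxy}-3-methylbenzaldehyde | O=Cc1cc(O[Si](C)(C)C(C)(C)C)cc(C)c1O[C@@](C)(C=C)CCC=C(C)C
F6 | step 20 | methyl 2-[bis(2,2,2-trifluoroethoxy)phosphoryl]-6-methylhept-5-enoate | COC(=O)C(CCC=C(C)C)P(=O)(OCC(F)(F)F)OCC(F)(F)F
F7 | step 20 | methyl (2Z,4R,6E,10R)-10-[4-(tert-butyldimethylsilyloxy)-2-methyl-6-vinylphenoxy]-6,10-dimethyl-2-(4-methylpent-3-en-1-yl)-4-(triethylsilyloxy)dodeca-2,6,11-trienoate | C=Cc1cc(O[Si](C)(C)C(C)(C)C)cc(C)c1O[C@@](C)(C=C)CC/C=C(C)/C[C@@H](O[Si](CC)(CC)CC)/C=C(\C(=O)OC)CCC=C(C)C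
F8 | step 20 | (5R)-5-{(2E,6R)-6-[4-(tert-butyldimethylsilyloxy)-2-methyl-6-vinylphenoxy]-2,6-dimethylocta-2,7-dien-1-yl}-3-(4-methylpent-3-en-1-yl)furan-2(5H)-one | C=Cc1cc(O[Si](C)(C)C(C)(C)C)cc(C)c1O[C@@](C)(C=C)CC/C=C(C)/C[C@@H]1C=C(CCC=C(C)C)C(=O)O1
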